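**Retrosynthetic overview**

1. Last bond, C11–C12: the α-methylene-γ-lactone is closed in the final step by Pd(II)-catalysed cyclocarbonylation (CO becomes C12) of the unprotected macrocyclic alkynol 32. The enabling feature is that the C6 hydroxyl and the C7 ethynyl group are vicinal and cis on the ten-membered carbocycle (a homopropargylic alcohol), so C6–O–C(=O)–Pd reaches the internal alkyne carbon C11 through a five-membered 5-exo-dig insertion, while O8 already carries the ester.
2. Ten-membered ring: ring-closing metathesis at C2=C3 between the (Z)-diene terminus and a vinyl epoxide. The C1–C10 epoxide is set before ring closure (Sharpless epoxidation of the C14 allylic alcohol), so a cyclic all-cis 1,3,5-triene, which would undergo 6π-electrocyclisation, never exists.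
3. C9–C10 and C10=C1: terminal epoxide C8–C9 plus triethyl phosphonoacetate gives an α-phosphono-γ-lactone; Horner–Wadsworth–Emmons reaction with acrolein, then DIBAL-H. O8 then takes silylated (Z)-2-(hydroxymethyl)but-2-enoic acid, made from crotonaldehyde.
4. C6/C7/C8 triad: chiral phosphoric acid-catalysed anti allylboration of (Z)-3-iodobut-2-enal with an (E)-γ-(silylethynyl)allylboronate sets C6 and C7; iodocarbonate cyclisation sets C8; the vinyl iodide becomes the (Z)-diene by Stille coupling.
5. Ring order: 1,3-dioxan-2-one (temporary) → oxirane C8–C9 (temporary) → γ-lactone O8/C14 (temporary) → oxirane C1–C10 → cyclodecadiene → α-methylene-γ-lactone.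

Key step: step 24

**Remarks and assumptions**

- Numbering (germacrane type): C6 lactone carbinol CH, C7 ring-fusion CH, C8 acyloxy CH, C9 CH2, C10 (quaternary, bears C14H2OH) and C1 epoxide carbons, C2=C3 and C4(C15H3)=C5 the (Z,Z)-diene, C11/C12/C13 α-carbon, carbonyl and exocyclic CH2. The target is (1R,6S,7R,8R,10R): O6, C11 and O8 are all cis on the ring (cis-fused lactone) and the epoxide is ring-cis.
- Assumption: (R)-TRIP directs the allyl group to the Re face of the formyl group of 7, as with other aryl and α,β-unsaturated aldehydes.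
- Assumption: in-flask species that differ from a numbered compound only by deprotonation (alkoxides, acetylides, carboxylates), and catalytic-cycle species other than 33, are not numbered.
- (R)-TRIP = (R)-3,3'-bis(2,4,6-triisopropylphenyl)-1,1'-binaphthyl-2,2'-diyl hydrogen phosphate.

**Route**

Step 1
Reactants: 1 (E)-pent-2-en-4-yn-1-ol
Product: 2 (E)-5-(triisopropylsilyl)pent-2-en-4-yn-1-ol
Conditions: EtMgBr (2.2 equiv), THF, 0 → 50 °C; TIPSCl (1.1 equiv), 50 °C; aq NH4Cl
Reagents that add atoms: chlorotriisopropylsilane CC(C)[Si](Cl)(C(C)C)C(C)C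
Why: C-silylation of the doubly magnesiated enynol, in which the alkynyl Grignard reacts with the hindered silyl chloride while the magnesium alkoxide does not; no stereocentre is formed and the (E)-alkene is untouched.

Step 2
Reactants: 2 (E)-5-(triisopropylsilyl)pent-2-en-4-yn-1-ol
Product: 3 (E)-γ-(silylethynyl)allyl pinacol boronate
Conditions: B2pin2 (1.2 equiv), [Pd(MeCN)4](BF4)2 (5 mol %), DMSO/MeOH 1:1, 40 °C
Reagents that add atoms: bis(pinacolato)diboron CC1(C)OB(OC1(C)C)B1OC(C)(C)C(C)(C)O1
Why: Palladium-catalysed direct borylation of an allylic alcohol through a π-allyl intermediate should place boron at the unsubstituted terminus and keep the conjugated (E)-enyne, giving the linear (E)-allylboronate.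

Step 3
Reactants: 4 but-2-yn-1-ol
Product: 6 (Z)-3-iodobut-2-en-1-ol, via cyclic alkenylalanate 5 (not isolated)
Conditions: Red-Al (1.5 equiv), THF, 0 °C → rt; then I2 (1.5 equiv), −78 °C; Rochelle salt
Reagents that add atoms: iodine II
Why: Alkoxide-directed trans-hydroalumination of a propargylic alcohol (hydride to C2, aluminium to C3 in a five-membered alanate) followed by iodinolysis with retention gives the (Z)-vinyl iodide with iodine cis to the carbinol carbon.

Step 4
Reactants: 6 (Z)-3-iodobut-2-en-1-ol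
Product: 7 (Z)-3-iodobut-2-enal
Conditions: MnO2 (15 equiv), CH2Cl2, rt; filtered and used at once
Reagents that add atoms: none
Why: Allylic oxidation with activated manganese dioxide is neutral and should leave the (Z)-iodoalkene geometry intact.

Step 5
Reactants: 3 (E)-γ-(silylethynyl)allyl pinacol boronate; 7 (Z)-3-iodobut-2-enal
Product: 9 (2Z,4R,5S)-2-iodo-5-[(triisopropylsilyl)ethynyl]hepta-2,6-dien-4-ol, via pinacol borate ester 8 (not isolated)
Conditions: (R)-TRIP (5 mol %), 4 Å MS, toluene, −30 °C; aq NaHCO3 work-up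
Reagents that add atoms: none
Why: Chiral phosphoric acid-catalysed allylboration through a closed chair (Zimmerman–Traxler) transition state, in which the (E)-γ-substituted boronate gives the anti relation of C6–OH and the C7 alkynyl group and the catalyst selects the Re face of the aldehyde, so C6 and C7 are set together in the absolute sense of the target.

Step 6
Reactants: 9 anti homoallylic alcohol
Product: 10 tert-butyl carbonate of 9
Conditions: Boc2O (2 equiv), DMAP (0.2 equiv), MeCN, rt
Reagents that add atoms: di-tert-butyl dicarbonate CC(C)(C)OC(=O)OC(=O)OC(C)(C)C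
Why: DMAP-catalysed O-acylation of the secondary alcohol installs the internal nucleophile for the next step; no stereocentre is touched.

Step 7
Reactants: 10 tert-butyl carbonate
Product: 11 all-equatorial cyclic iodocarbonate (4-iodomethyl-1,3-dioxan-2-one)
Conditions: IBr (1.3 equiv), toluene, −85 °C; aq Na2S2O3
Reagents that add atoms: iodine monobromide IBr
Why: Iodocarbonate cyclisation in which the carbonate carbonyl opens the iodonium ion of the terminal vinyl group in the 6-exo mode through a chair with the C6, C7 and C8 substituents all equatorial, which sets C8 syn to O6 and anti to the C7 alkynyl group; the iodo-substituted alkene and the silylalkyne are too electron-poor to compete for the electrophile.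

Step 8
Reactants: 11 cyclic iodocarbonate
Product: 13 epoxy alcohol (C8–C9 oxirane and free C6–OH), via iodo diol 12 (not isolated)
Conditions: K2CO3 (3 equiv), MeOH, rt
Reagents that add atoms: none
Why: Methanolysis of the cyclic carbonate followed by 3-exo-tet displacement of the primary iodide by the C8 alkoxide forms the terminal epoxide; C8 keeps its configuration because only the C9–I bond is broken, and the triisopropylsilyl alkyne is stable to these conditions.

Step 9
Reactants: 13 epoxy alcohol
Product: 14 C6 tert-butyldimethylsilyl ether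
Conditions: TBSCl (1.5 equiv), imidazole (3 equiv), DMAP (cat.), DMF, 35 °C
Reagents that add atoms: tert-butylchlorodimethylsilane C[Si](C)(Cl)C(C)(C)C
Why: Standard silylation under non-Lewis-acidic conditions protects O6 without opening the epoxide; no stereocentre is touched.

Step 10
Reactants: 14 vinyl iodide epoxide
Product: 15 (Z)-diene epoxide
Conditions: tributyl(vinyl)stannane (1.3 equiv), Pd2(dba)3 (2.5 mol %), AsPh3 (10 mol %), NMP, rt
Reagents that add atoms: tributyl(vinyl)stannane C=C[Sn](CCCC)(CCCC)CCCC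
Why: Stille coupling proceeds with retention at the vinyl iodide, so the new vinyl group (C3) stays cis to C6, and the isolated, non-allylic epoxide is inert to Pd(0).

Step 11
Reactants: 15 (Z)-diene epoxide
Product: 17 α-(diethoxyphosphoryl)-γ-butyrolactone, via hydroxy phosphonoester 16 (not isolated)
Conditions: triethyl phosphonoacetate (2 equiv), NaH (2 equiv), DME, 70 °C; aq NH4Cl
Reagents that add atoms: triethyl phosphonoacetate CCOC(=O)CP(=O)(OCC)OCC
Why: The phosphonoacetate anion opens the terminal epoxide at C9 and the C8 alkoxide lactonises onto the ethyl ester (5-exo-trig), which forms the C9–C10 bond and masks O8 and C14 in one temporary ring; C8 is untouched and the new C10 centre (epimer mixture) is destroyed in step 12.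

Step 12
Reactants: 17 α-phosphono lactone
Product: 18 (E)-α-(prop-2-enylidene)-γ-butyrolactone
Conditions: KOtBu (1.1 equiv), THF, 0 °C; acrolein (3 equiv), 0 °C → rt
Reagents that add atoms: acrolein C=CC=O
Why: Horner–Wadsworth–Emmons olefination of an α-phosphono lactone should give mainly the (E)-alkylidene lactone, in which the new vinyl group (C2) is cis to C9 and trans to the carbonyl, as the target epoxide requires.

Step 13
Reactants: 18 (E)-alkylidene lactone
Product: 19 diol (C8–OH and C14–OH)
Conditions: DIBAL-H (4.5 equiv), CH2Cl2, −78 → 0 °C; Rochelle salt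
Reagents that add atoms: none
Why: 1,2-Reduction of the conjugated lactone opens the temporary ring to the C14 allylic alcohol and the C8 secondary alcohol without touching the alkene geometry or any stereocentre.

Step 14
Reactants: 19 diol
Product: 20 C14 triethylsilyl ether
Conditions: TESCl (1.05 equiv), imidazole (2 equiv), CH2Cl2, −40 °C
Reagents that add atoms: chlorotriethylsilane CC[Si](Cl)(CC)CC
Why: The primary allylic hydroxyl is silylated much faster than the hindered secondary C8 hydroxyl, which leaves O8 free for the side chain.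

Step 15
Reactants: 21 (E)-but-2-enal
Product: 22 (Z)-2-iodobut-2-enal
Conditions: I2 (1.5 equiv), K2CO3 (1.2 equiv), DMAP (0.2 equiv), THF/H2O 1:1, rt
Reagents that add atoms: iodine II
Why: Amine-catalysed α-iodination of an enal (conjugate addition of DMAP, iodination of the enolate, elimination) gives the (Z)-α-iodo enal in which the methyl group stays trans to the formyl group.

Step 16
Reactants: 22 (Z)-2-iodobut-2-enal
Product: 23 (Z)-2-iodobut-2-en-1-ol
Conditions: NaBH4 (1 equiv), CeCl3·7H2O (1 equiv), MeOH, 0 °C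
Reagents that add atoms: none
Why: Luche reduction is 1,2-selective and leaves the vinyl iodide and its geometry intact.

Step 17
Reactants: 23 (Z)-2-iodobut-2-en-1-ol
Product: 24 (Z)-tert-butyl[(2-iodobut-2-en-1-yl)oxy]dimethylsilane
Conditions: TBSCl (1.2 equiv), imidazole (2 equiv), CH2Cl2, rt
Reagents that add atoms: tert-butylchlorodimethylsilane C[Si](C)(Cl)C(C)(C)C
Why: Routine silylation of a primary allylic alcohol protects the side-chain hydroxyl for the carboxylation and the esterification.

Step 18
Reactants: 24 silyl ether of the iodo alcohol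
Product: 26 (Z)-2-{[(tert-butyldimethylsilyl)oxy]methyl}but-2-enoic acid, via alkenyllithium 25 (not isolated)
Conditions: t-BuLi (2.1 equiv), Et2O, −78 °C; CO2 (gas), −78 °C → 0 °C; cold 1 M HCl
Reagents that add atoms: carbon dioxide O=C=O
Why: Iodine–lithium exchange and carboxylation both occur with retention at the sp2 carbon, so the carboxyl group ends up cis to the methyl group, which is the geometry of the side chain in the target.

Step 19
Reactants: 20 C14 triethylsilyl ether with free C8–OH; 26 silylated side-chain acid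
Product: 28 C8 ester, via mixed anhydride 27 (not isolated)
Conditions: 26 (1.5 equiv), 2,4,6-trichlorobenzoyl chloride (1.5 equiv), Et3N (2 equiv), THF, 0 °C; then 20, DMAP (2 equiv), toluene, rt
Reagents that add atoms: none
Why: Yamaguchi esterification acylates the hindered secondary alcohol at room temperature, where isomerisation of the (Z)-enoate is not expected, and C8 is acylated on oxygen with retention.

Step 20
Reactants: 28 C8 ester with C14–OTES
Product: 29 C14 allylic alcohol
Conditions: PPTS (0.1 equiv), MeOH/CH2Cl2 1:1, 0 °C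
Reagents that add atoms: none
Why: A primary triethylsilyl ether is cleaved by mild acid much faster than the tert-butyldimethylsilyl ethers or the silylalkyne, which frees the directing hydroxyl for the epoxidation.

Step 21
Reactants: 29 C14 allylic alcohol
Product: 30 (1R,10R)-epoxy alcohol
Conditions: Ti(OiPr)4 (10 mol %), D-(−)-diethyl tartrate (12 mol %), t-BuOOH (2 equiv, in isooctane), 4 Å MS, CH2Cl2, −20 °C
Reagents that add atoms: tert-butyl hydroperoxide CC(C)(C)OO
Why: Sharpless asymmetric epoxidation is confined to the alkene of the free allylic alcohol (C10=C1), and D-(−)-tartrate should deliver oxygen to the face that gives the (1R,10R) epoxide under reagent control, independent of the remote C6–C8 centres.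

Step 22
Reactants: 30 epoxy alcohol (seco-triene)
Product: 31 ten-membered (2Z,4Z)-diene epoxide
Conditions: second-generation ruthenium benzylidene NHC metathesis catalyst [(H2IMes)(PCy3)Cl2Ru=CHPh] (10 mol %), CH2Cl2 (1 mM), 40 °C
Reagents that add atoms: none
Why: Ring-closing metathesis joins the two monosubstituted alkene termini (the trisubstituted alkenes, the enoate and the silylalkyne are much less reactive), the (Z)-C4=C5 alkene and the cis-epoxide act as turn elements, and the ten-membered ring should enforce the (Z)-C2=C3 geometry.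

Step 23
Reactants: 31 silylated macrocycle
Product: 32 macrocyclic alkynyl triol
Conditions: TBAF (6 equiv), AcOH (6 equiv), THF, 0 °C → rt
Reagents that add atoms: none
Why: Buffered fluoride removes both tert-butyldimethylsilyl ethers and the C-triisopropylsilyl group in one operation, and the buffer should suppress epoxide migration and O8→O6 acyl shift.

Step 24
Reactants: 32 macrocyclic alkynyl triol
Product: 34 target CNP0165856.1, via alkoxycarbonylpalladium chloride 33 (not isolated)
Conditions: PdCl2 (10 mol %), thiourea (10 mol %), CO (1 atm), anhydrous acetone, 50 °C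
Reagents that add atoms: carbon monoxide [C-]#[O+]
Why: Palladium(II)-catalysed cyclocarbonylation of a homopropargylic alcohol: the C6 hydroxyl and CO give the alkoxycarbonyl–Pd(II) species 33, whose Pd–C(=O)O bond adds syn across the tethered C7 ethynyl group so that C12 bonds to the internal alkyne carbon C11, and protonolysis of the exocyclic vinyl–Pd bond by the HCl released in the first stage forms the =CH2 group and returns Pd(II). The closest known reaction type is the cyclocarbonylation of cis- and trans-2-ethynylcycloalkanols to cis- and trans-fused α-methylene-γ-butyrolactones, which is stereospecific at the carbinol centre. The five-membered lactone closes in the 5-exo-dig mode by C11–C12 bond formation, because the 6-endo alternative would require a trans double bond in a six-membered ring after syn insertion. No new stereocentre is formed: C6 and C7 are untouched and their cis relation on the ten-membered ring becomes the cis ring fusion. The step needs selection among three hydroxyls and between O6 and O8: only the C6 alkoxycarbonyl can reach the alkyne through a five-membered transition state (the C14 and side-chain hydroxyls would need eight-membered or larger insertions and their carbonyl–Pd species should simply revert), and O8 is blocked by the ester from step 19. The redox-neutral Pd(II) cycle without phosphine or reductant is chosen so that Pd(0), which would ionise the dienyl epoxide, is not generated on purpose, and the step is placed last so that the α-methylene lactone never meets fluoride, base or a metathesis catalyst.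

**Compound list**

1 | (E)-pent-2-en-4-yn-1-ol | C#C/C=C/CO | starting material
2 | (E)-5-(triisopropylsilyl)pent-2-en-4-yn-1-ol | CC(C)[Si](C(C)C)(C(C)C)C#C/C=C/CO | intermediate
3 | (E)-4,4,5,5-tetramethyl-2-[5-(triisopropylsilyl)pent-2-en-4-yn-1-yl]-1,3,2-dioxaborolane | CC(C)[Si](C(C)C)(C(C)C)C#C/C=C/CB1OC(C)(C)C(C)(C)O1 | intermediate
4 | but-2-yn-1-ol | CC#CCO | starting material
5 | sodium cyclic (Z)-alkenylalanate (2,2-bis(2-methoxyethoxy)-3-methyl-2,5-dihydro-1,2-oxaaluminol-2-uide) | CC1=CCO[Al-]1(OCCOC)OCCOC.[Na+] | intermediate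
6 | (Z)-3-iodobut-2-en-1-ol | C/C(I)=C/CO | intermediate
7 | (Z)-3-iodobut-2-enal | C/C(I)=C/C=O | intermediate
8 | pinacol borate ester of 9 (O6–B) | C/C(I)=C/[C@H](OB1OC(C)(C)C(C)(C)O1)[C@@H](C=C)C#C[Si](C(C)C)(C(C)C)C(C)C | intermediate
9 | (2Z,4R,5S)-2-iodo-5-[(triisopropylsilyl)ethynyl]hepta-2,6-dien-4-ol (C6–OH and C7 alkynyl anti) | C/C(I)=C/[C@H](O)[C@@H](C=C)C#C[Si](C(C)C)(C(C)C)C(C)C | intermediate
10 | tert-butyl carbonate of 9 | C/C(I)=C/[C@H](OC(=O)OC(C)(C)C)[C@@H](C=C)C#C[Si](C(C)C)(C(C)C)C(C)C | intermediate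
11 | all-equatorial (4,6-cis, 5-trans) 4-(iodomethyl)-6-[(Z)-2-iodoprop-1-enyl]-5-[(triisopropylsilyl)ethynyl]-1,3-dioxan-2-one | C/C(I)=C/[C@@H]1OC(=O)O[C@H](CI)[C@H]1C#C[Si](C(C)C)(C(C)C)C(C)C | intermediate
12 | iodo diol (C9 iodide; C6 and C8 hydroxyls syn, C7 alkynyl anti to both) | C/C(I)=C/[C@H](O)[C@@H]([C@H](O)CI)C#C[Si](C(C)C)(C(C)C)C(C)C | intermediate
13 | epoxy alcohol (C8–C9 oxirane, free C6–OH) | C/C(I)=C/[C@H](O)[C@@H]([C@H]1CO1)C#C[Si](C(C)C)(C(C)C)C(C)C | intermediate
14 | C6 tert-butyldimethylsilyl ether of 13 | C/C(I)=C/[C@H](O[Si](C)(C)C(C)(C)C)[C@@H]([C@H]1CO1)C#C[Si](C(C)C)(C(C)C)C(C)C | intermediate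
15 | (Z)-diene epoxide (vinyl C3 in place of iodine, cis to C6) | C=C/C(C)=C\[C@H](O[Si](C)(C)C(C)(C)C)[C@@H]([C@H]1CO1)C#C[Si](C(C)C)(C(C)C)C(C)C | intermediate
16 | ring-opened adduct, ethyl 2-(diethoxyphosphoryl)-4-hydroxy ester (C8–OH; C10 epimers) | C=C/C(C)=C\[C@H](O[Si](C)(C)C(C)(C)C)[C@@H]([C@H](O)CC(C(=O)OCC)P(=O)(OCC)OCC)C#C[Si](C(C)C)(C(C)C)C(C)C | intermediate
17 | α-(diethoxyphosphoryl)-γ-butyrolactone (O8–C14 lactone; C10 epimers) | C=C/C(C)=C\[C@H](O[Si](C)(C)C(C)(C)C)[C@@H]([C@H]1CC(P(=O)(OCC)OCC)C(=O)O1)C#C[Si](C(C)C)(C(C)C)C(C)C | intermediate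
18 | (E)-α-(prop-2-enylidene)-γ-butyrolactone | C=C/C(C)=C\[C@H](O[Si](C)(C)C(C)(C)C)[C@@H]([C@H]1C/C(=C\C=C)C(=O)O1)C#C[Si](C(C)C)(C(C)C)C(C)C | intermediate
19 | diol (C8–OH and C14–OH; (E)-2-substituted penta-2,4-dien-1-ol) | C=C/C(C)=C\[C@H](O[Si](C)(C)C(C)(C)C)[C@@H]([C@H](O)C/C(CO)=C\C=C)C#C[Si](C(C)C)(C(C)C)C(C)C | intermediate
20 | C14 triethylsilyl ether of 19 | C=C/C(C)=C\[C@H](O[Si](C)(C)C(C)(C)C)[C@@H]([C@H](O)C/C(CO[Si](CC)(CC)CC)=C\C=C)C#C[Si](C(C)C)(C(C)C)C(C)C | intermediate
21 | (E)-but-2-enal | C/C=C/C=O | starting material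
22 | (Z)-2-iodobut-2-enal | C/C=C(\I)C=O | intermediate
23 | (Z)-2-iodobut-2-en-1-ol | C/C=C(\I)CO | intermediate
24 | (Z)-tert-butyl[(2-iodobut-2-en-1-yl)oxy]dimethylsilane | C/C=C(\I)CO[Si](C)(C)C(C)(C)C | intermediate
25 | alkenyllithium from 24 (lithium cis to the methyl group) | C/C=C(\[Li])CO[Si](C)(C)C(C)(C)C | intermediate
26 | (Z)-2-{[(tert-butyldimethylsilyl)oxy]methyl}but-2-enoic acid | C/C=C(\C(=O)O)CO[Si](C)(C)C(C)(C)C | intermediate
27 | mixed anhydride of 26 with 2,4,6-trichlorobenzoic acid | C/C=C(\C(=O)OC(=O)c1c(Cl)cc(Cl)cc1Cl)CO[Si](C)(C)C(C)(C)C | intermediate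
28 | C8 ester of 20 with 26 (C14–OTES) | C=C/C(C)=C\[C@H](O[Si](C)(C)C(C)(C)C)[C@@H]([C@H](OC(=O)/C(=C\C)CO[Si](C)(C)C(C)(C)C)C/C(CO[Si](CC)(CC)CC)=C\C=C)C#C[Si](C(C)C)(C(C)C)C(C)C | intermediate
29 | C14 allylic alcohol | C=C/C(C)=C\[C@H](O[Si](C)(C)C(C)(C)C)[C@@H]([C@H](OC(=O)/C(=C\C)CO[Si](C)(C)C(C)(C)C)C/C(CO)=C\C=C)C#C[Si](C(C)C)(C(C)C)C(C)C | intermediate
30 | (1R,10R)-epoxy alcohol (seco-triene) | C=C/C(C)=C\[C@H](O[Si](C)(C)C(C)(C)C)[C@@H]([C@H](OC(=O)/C(=C\C)CO[Si](C)(C)C(C)(C)C)C[C@]1(CO)O[C@@H]1C=C)C#C[Si](C(C)C)(C(C)C)C(C)C | intermediate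
31 | ten-membered (2Z,4Z)-diene epoxide with C6–OTBS, C7 silylethynyl and the silylated C8 ester | CC(C)[Si](C(C)C)(C(C)C)C#C[C@H]1[C@@H](O[Si](C)(C)C(C)(C)C)/C=C(C)\C=C/[C@H]2O[C@@]2(CO)C[C@H]1OC(=O)/C(=C\C)CO[Si](C)(C)C(C)(C)C | intermediate
32 | macrocyclic alkynyl triol (free C6–OH, C14–OH and side-chain OH; C7 ethynyl) | C#C[C@H]1[C@@H](O)/C=C(C)\C=C/[C@H]2O[C@@]2(CO)C[C@H]1OC(=O)/C(=C\C)CO | intermediate
33 | alkoxycarbonylpalladium(II) chloride at O6 (thiourea-ligated) | C#C[C@H]1[C@@H](OC(=O)[Pd]Cl)/C=C(C)\C=C/[C@H]2O[C@@]2(CO)C[C@H]1OC(=O)/C(=C\C)CO | intermediate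
34 | CNP0165856.1 | C=C1C(=O)O[C@H]2/C=C(C)\C=C/[C@H]3O[C@@]3(CO)C[C@@H](OC(=O)/C(=C\C)CO)[C@@H]12 | target

**Step count and risks**

Total step count: 24. Longest linear sequence: 18 steps (steps 1, 2, 5–14, 19–24, from 1 to 34).

Steps most likely to fail:

1. Step 24 (key step). What may go wrong: opening of the dienyl epoxide by adventitious Pd(0) or by the HCl shuttle, or ionisation of the dienylic C6–O bond, in competition with the carbonylation. Fallback (radical closure of the same C11–C12 bond, known chemistry), from 32 back to 34: the two primary hydroxyls of 32 are silylated selectively (TBSCl, imidazole, DMF, −20 °C) to give the bis(silyl ether) with free C6–OH F1. Acylation with phenyl selenochloroformate and pyridine gives the Se-phenyl selenocarbonate F2. Slow addition of Bu3SnH with AIBN (benzene, 80 °C) generates the alkoxycarbonyl radical, which closes 5-exo-dig onto the alkyne to give the bis(silyl) α-methylene lactone F3. HF·pyridine (THF, 0 °C) then gives 34.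

2. Step 22. What may go wrong: oligomerisation by cross metathesis, or failure of the strained ten-membered ring to close. Fallback (ring closure at C3–C4 by a palladium-free Stille-type coupling), from 14 back to 31:
   - Commercial (Z)-3-(tributylstannyl)prop-2-en-1-ol is oxidised with MnO2 to (Z)-3-(tributylstannyl)prop-2-enal F4.
   - 14, with its vinyl iodide kept, is treated with sodium triethyl phosphonoacetate as in step 11 to give, through the ring-opened hydroxy phosphonoester F5, the iodo phosphono lactone F6.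
   - Horner–Wadsworth–Emmons reaction of F6 with F4 gives the (Z)-stannyl alkylidene lactone F7.
   - DIBAL-H gives the stannyl diol F8, and TESCl gives the C14 triethylsilyl ether F9.
   - Yamaguchi esterification with 26 (through 27) gives the ester F10, and PPTS/MeOH gives the allylic alcohol F11.
   - Sharpless epoxidation with D-(−)-diethyl tartrate gives the stannyl epoxy alcohol F12.
   - Copper(I) thiophene-2-carboxylate (NMP, 0 °C → rt, high dilution) couples the (Z)-vinylstannane with the (Z)-vinyl iodide intramolecularly to give 31.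

3. Step 5. What may go wrong: low reactivity of the conjugated allylboronate or poor facial selectivity, which would erode the absolute and relative configuration at C6/C7. Fallback (chromium-mediated allylation), from 2 back to 9: 2 is converted with CBr4 and PPh3 into (E)-(5-bromopent-3-en-1-yn-1-yl)triisopropylsilane F13. F13 is added to 7 in a catalytic asymmetric Nozaki–Hiyama–Kishi allylation (CrCl2 cat., chiral sulfonamide ligand, Mn, Cp2ZrCl2, THF), which is anti-selective through the (E)-allylchromium chair transition state and gives 9.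

Further compounds
F1 | step 24 | bis(tert-butyldimethylsilyl) ether of 32 at O14 and the side-chain oxygen (free C6–OH) | C#C[C@H]1[C@@H](O)/C=C(C)\C=C/[C@H]2O[C@@]2(CO[Si](C)(C)C(C)(C)C)C[C@H]1OC(=O)/C(=C\C)CO[Si](C)(C)C(C)(C)C
F2 | step 24 | Se-phenyl selenocarbonate of F1 at O6 | C#C[C@H]1[C@@H](OC(=O)[Se]c3ccccc3)/C=C(C)\C=C/[C@H]2O[C@@]2(CO[Si](C)(C)C(C)(C)C)C[C@H]1OC(=O)/C(=C\C)CO[Si](C)(C)C(C)(C)C
F3 | step 24 | bis(tert-butyldimethylsilyl) ether of 34 | C=C1C(=O)O[C@H]2/C=C(C)\C=C/[C@H]3O[C@@]3(CO[Si](C)(C)C(C)(C)C)C[C@@H](OC(=O)/C(=C\C)CO[Si](C)(C)C(C)(C)C)[C@@H]12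
F4 | step 22 | (Z)-3-(tributylstannyl)prop-2-enal | O=C/C=C\[Sn](CCCC)(CCCC)CCCC
F5 | step 22 | ring-opened hydroxy phosphonoester from 14 (vinyl iodide kept) | C/C(I)=C/[C@H](O[Si](C)(C)C(C)(C)C)[C@@H]([C@H](O)CC(C(=O)OCC)P(=O)(OCC)OCC)C#C[Si](C(C)C)(C(C)C)C(C)C
F6 | step 22 | iodo α-(diethoxyphosphoryl)-γ-butyrolactone | C/C(I)=C/[C@H](O[Si](C)(C)C(C)(C)C)[C@@H]([C@H]1CC(P(=O)(OCC)OCC)C(=O)O1)C#C[Si](C(C)C)(C(C)C)C(C)C
F7 | step 22 | (E)-α-[(Z)-3-(tributylstannyl)prop-2-enylidene]-γ-butyrolactone | C/C(I)=C/[C@H](O[Si](C)(C)C(C)(C)C)[C@@H]([C@H]1C/C(=C\C=C/[Sn](CCCC)(CCCC)CCCC)C(=O)O1)C#C[Si](C(C)C)(C(C)C)C(C)C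
F8 | step 22 | stannyl diol (C8–OH and C14–OH) | C/C(I)=C/[C@H](O[Si](C)(C)C(C)(C)C)[C@@H]([C@H](O)C/C(CO)=C\C=C/[Sn](CCCC)(CCCC)CCCC)C#C[Si](C(C)C)(C(C)C)C(C)C
F9 | step 22 | C14 triethylsilyl ether of F8 | C/C(I)=C/[C@H](O[Si](C)(C)C(C)(C)C)[C@@H]([C@H](O)C/C(CO[Si](CC)(CC)CC)=C\C=C/[Sn](CCCC)(CCCC)CCCC)C#C[Si](C(C)C)(C(C)C)C(C)C
F10 | step 22 | C8 ester of F9 with 26 | C/C(I)=C/[C@H](O[Si](C)(C)C(C)(C)C)[C@@H]([C@H](OC(=O)/C(=C\C)CO[Si](C)(C)C(C)(C)C)C/C(CO[Si](CC)(CC)CC)=C\C=C/[Sn](CCCC)(CCCC)CCCC)C#C[Si](C(C)C)(C(C)C)C(C)C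
F11 | step 22 | C14 allylic alcohol from F10 | C/C(I)=C/[C@H](O[Si](C)(C)C(C)(C)C)[C@@H]([C@H](OC(=O)/C(=C\C)CO[Si](C)(C)C(C)(C)C)C/C(CO)=C\C=C/[Sn](CCCC)(CCCC)CCCC)C#C[Si](C(C)C)(C(C)C)C(C)C
F12 | step 22 | (1R,10R)-epoxy alcohol with (Z)-vinylstannane and (Z)-vinyl iodide | C/C(I)=C/[C@H](O[Si](C)(C)C(C)(C)C)[C@@H]([C@H](OC(=O)/C(=C\C)CO[Si](C)(C)C(C)(C)C)C[C@]1(CO)O[C@@H]1/C=C\[Sn](CCCC)(CCCC)CCCC)C#C[Si](C(C)C)(C(C)C)C(C)C
F13 | step 5 | (E)-(5-bromopent-3-en-1-yn-1-yl)triisopropylsilane | CC(C)[Si](C(C)C)(C(C)C)C#C/C=C/CBr
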